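**Retrosynthetic overview**
1. Last disconnections: the γ-lactone (C19–O7, from a dimethylamide and a C7/C8 acetonide), C11=C20 (from a C11 nitro group via the ketone) and C5=C6 (ring-closing metathesis), leading back to nitrocyclohexanone 18.
2. Key disconnection of ring A at C12–C13 and C1–C10: a [3+3] carbocyclization of diketone 16 (C13–C14–C1) with 2-nitroallyl acetate 12 (C12–C11–C10), convergent and self-correcting at C1/C10.
3. Enabling feature: ring A (C1, C10, C11, C12, C13, C14) is a 4-methylenecyclohexane in which C11 (bearing exocyclic C20) is flanked by C10 and C12 and lies para to oxygenated C14, while C1 sits between oxygenated C14 and C2. At the ketone level this is a 2-methyl-1,3-diketone (nucleophilic at C1 and α′-C13) plus a 2-nitroallyl unit (electrophilic at C10 and C12, NO2 as latent C11=C20).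
4. Fragment 12 comes from diacetone-D-glucose (C6–C10 = sugar C1–C5; C8 and C17 set by an aldol on the 3-ulose); fragment 16 comes from 3-methylpentane-2,4-dione.
5. Ring order: ring A (six-membered, step 8), then the ten-membered ring (step 13), then the γ-lactone (step 16).

Key step: step 8

Remark (chemistry): positions are numbered as in the briarane skeleton of 26 (C15 on C1, C16 on C5, C17/C18/C19 = lactone α-carbon, its methyl and carbonyl, C20 on C11); it is assumed that C11 of 18–23, the carbinol carbons of 11 and the anomeric carbon of 6 can be carried as epimer mixtures, because each is later made sp2 or destroyed.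

**Step 1**
Reactants: 1 diacetone-D-glucose
Product: 2 1,2:5,6-di-O-isopropylidene-α-D-ribo-hexofuranos-3-ulose
Conditions: TEMPO (cat.), KBr (cat.), NaOCl, NaHCO3, CH2Cl2/H2O, 0 °C; ketone dried azeotropically
Reagents that add atoms: none
Why: TEMPO/hypochlorite oxidation of the only free (secondary) hydroxyl should give the ketone without touching the acetals; no new stereocentre.

**Step 2**
Reactants: 2 the 3-ulose; 3 N,N-dimethylpropanamide
Product: 5 (2R)-2-(1,2:5,6-di-O-isopropylidene-α-D-allofuranos-3-C-yl)-N,N-dimethylpropanamide, via lithium (Z)-enolate 4 (not isolated)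
Conditions: LiN(i-Pr)2, THF, −78 °C; 2 added at −78 °C; AcOH quench at −78 °C
Reagents that add atoms: none
Why: Aldol addition of the amide (Z)-enolate to the ketone: attack on the convex β-face of the cis-fused bicycle (anti to the 1,2-acetonide) should set C8, and the closed Zimmerman–Traxler-type transition state with the amide group over the unhindered C7 side and the enolate hydrogen over the ring should set C17.

**Step 3**
Reactants: 5 the aldol adduct
Product: 6 3-C-[(1R)-1-(dimethylcarbamoyl)ethyl]-2,3:5,6-di-O-isopropylidene-D-allofuranose (lactol)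
Conditions: TsOH·H2O (cat.), acetone, rt
Reagents that add atoms: none
Why: Acid-catalysed acetal migration to the thermodynamic 2,3-O-isopropylidene furanose (cis-diol of the allo series) should tie O7 to the tertiary O8, free the lactol (masked C6 aldehyde) and leave O9 as the ring oxygen; no stereocentre is touched.

**Step 4**
Reactants: 6 the lactol
Product: 8 open-chain C9 acetate with a vinyl group on the C7/C8 dioxolane, via potassium alkoxide 7 (not isolated)
Conditions: Ph3PCH3Br, KOt-Bu, THF, 0 °C → reflux; then Ac2O, DMAP (cat.), 0 °C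
Reagents that add atoms: methyltriphenylphosphonium bromide, C[P+](c1ccccc1)(c1ccccc1)c1ccccc1.[Br-]; acetic anhydride, CC(=O)OC(C)=O
Why: Wittig methylenation of the open hydroxy-aldehyde form of the lactol frees O9 as its alkoxide, which is acetylated in the same flask so that the γ-hydroxy amide is never isolated; no new stereocentre.

**Step 5**
Reactants: 8 the C9 acetate
Product: 9 α-acetoxy aldehyde (C10 aldehyde)
Conditions: H5IO6 (1.3 equiv), EtOAc, rt
Reagents that add atoms: none
Why: Periodic acid should hydrolyse the terminal dioxolane selectively and cleave the resulting 1,2-diol (glycol cleavage) under non-basic conditions, so C9 keeps its configuration.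

**Step 6**
Reactants: 9 the aldehyde; 10 2-nitroethanol
Product: 12 (E)-2-nitroallyl acetate (C10=C11 nitroalkene with C12 acetoxymethyl), via nitro diol 11 (not isolated)
Conditions: 10, i-Pr2NEt (0.2 equiv), THF, 0 °C; then Ac2O, Et3N, DMAP (cat.), CH2Cl2, 0 °C → rt
Reagents that add atoms: acetic anhydride, CC(=O)OC(C)=O
Why: Henry (nitroaldol) addition followed by acetylation and E1cB loss of the C10 acetate should give the conjugated, more substituted nitroalkene (acetate-mediated allylic transposition funnels the 1-substituted isomer to it); the two new carbinol centres are destroyed and the E geometry is the thermodynamic one.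

**Step 7**
Reactants: 13 3-methylpentane-2,4-dione; 14 3-bromo-2-methylprop-1-ene
Product: 16 3,7-dimethyloct-7-ene-2,4-dione, via dilithium dienolate 15 (not isolated)
Conditions: LiN(i-Pr)2 (2.1 equiv), THF, −78 → 0 °C; then 14, −78 → 0 °C; aq. HCl
Reagents that add atoms: none
Why: γ-Alkylation of the β-diketone dianion at a terminal methyl (the more basic carbanion site) by SN2 displacement of the allylic bromide; the two methyl groups of 13 are equivalent and no configurationally stable stereocentre is formed.

**Step 8**
Reactants: 12 the 2-nitroallyl acetate; 16 the diketone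
Product: 18 nitrocyclohexanone with ring A closed (C11 epimers), via nitroallyl diketone 17 (not isolated)
Conditions: Cs2CO3 (1.5 equiv), MeCN (0.02 M), 0 → 40 °C; 16 added slowly to 12
Reagents that add atoms: none
Why: The cesium diketonate of 16 adds through C1 to C10 of nitroalkene 12 (Michael addition), the nitronate expels acetate from C12 (E1cB, overall SN2′) to give terminal nitroalkene 17, and the cesium enolate of the methyl ketone then adds through C13 to C12 (intramolecular Michael addition); this is the two-stage [3+3] carbocyclization known for 2-nitroallyl esters with ketone-derived α,α′-bis-nucleophiles. Ring A closes in a 6-endo-trig mode at C12, and no other ring is formed. C10 should be set by Felkin–Anh-type addition anti to the C9–OAc bond with H-9 eclipsing the nitroalkene (allylic strain); C1 should be set in the ring closure through a chair transition state in which the C9 branch is pseudoaxial (A(1,2) strain with the nitro group), the larger C2 acyl chain lies anti to it and the methyl group is equatorial next to the enolate oxygen, so that C2 and C9 end up trans. The first addition is reversible (acetate re-addition at C12 and retro-Michael loss of the diketonate), so the E and Z isomers of 12 and the C1 and C10 epimers of 17 should be funnelled through this one cyclization, while C11 stays an inconsequential epimer mixture that becomes the C11=C20 carbon later. The step needs attack at C10 before C12 (secured by the nitroalkene polarity and the absence of nucleophilic amines), ring closure through the methyl carbon C13 and not the methylene C3 (less substituted enolate terminus, less crowded transition state), and C- over O-cyclization (O-adducts revert).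

**Step 9**
Reactants: 18 the nitrocyclohexanone
Product: 19 axial C14 alcohol
Conditions: LiBH(s-Bu)3 (1.1 equiv), THF, −78 °C; AcOH quench at −78 °C
Reagents that add atoms: none
Why: Ketone reduction by a bulky trialkylborohydride: equatorial attack on the ring ketone of the chair with the C2 and C9 branches equatorial and the C1 methyl axial should give the axial C14 alcohol (trans to the methyl), while the acyclic neopentyl-type C2 ketone reacts much more slowly at −78 °C and C–H deprotonation of the nitroalkane is slow.

**Step 10**
Reactants: 19 the C14 alcohol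
Product: 20 C14 acetate
Conditions: Ac2O, pyridine, DMAP (cat.), CH2Cl2, rt
Reagents that add atoms: acetic anhydride, CC(=O)OC(C)=O
Why: DMAP-catalysed esterification of the hindered secondary alcohol; the remaining C2 ketone cannot enolize toward C1.

**Step 11**
Reactants: 20 the keto acetate
Product: 21 (2R)-alcohol
Conditions: (S)-2-methyl-CBS-oxazaborolidine (0.3 equiv), catecholborane (1.5 equiv), toluene, −78 → −40 °C
Reagents that add atoms: none
Why: Corey–Bakshi–Shibata reduction: the (S)-oxazaborolidine differentiates the quaternary C1 (large) from the C3 methylene (small) and should deliver hydride to give the (2R)-alcohol under reagent control; catecholborane does not hydroborate the alkenes at low temperature.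

**Step 12**
Reactants: 21 the C2 alcohol
Product: 22 C2 propionate
Conditions: (EtCO)2O, Et3N, DMAP (cat.), CH2Cl2, rt
Reagents that add atoms: propionic anhydride, CCC(=O)OC(=O)CC
Why: DMAP-catalysed acylation of the only free hydroxyl.

**Step 13**
Reactants: 22 the diene
Product: 23 bicyclic nitro compound with the ten-membered ring closed (5Z)
Conditions: (H2IMes)(PCy3)Cl2Ru=CHPh (second-generation Grubbs catalyst, 10 mol%), toluene (0.5 mM), 80 °C
Reagents that add atoms: none
Why: Ring-closing metathesis between the vinyl group and the 1,1-disubstituted alkene under high dilution: the trans C2/C9 branches on ring A and the cis-dioxolane pre-organize the chain ends, the ten-membered ring should allow only the Z (ring-cis) trisubstituted alkene, and no other alkene competes because C11 still carries the nitro group.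

**Step 14**
Reactants: 23 the macrocyclic nitro compound
Product: 24 C11 ketone
Conditions: TiCl3 (aq., 6 equiv), NH4OAc buffer, THF/H2O, rt
Reagents that add atoms: water, O
Why: Reductive Nef reaction: trivalent titanium reduces the secondary nitro group to the imine, which hydrolyses to the ketone under buffered, non-basic conditions that spare the β-acetoxy ketone and the esters.

**Step 15**
Reactants: 24 the C11 ketone
Product: 25 11(20)-methylene amide acetonide
Conditions: Zn, CH2Br2, TiCl4 (Lombardo reagent, pre-formed in THF), CH2Cl2, 0 °C → rt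
Reagents that add atoms: dibromomethane, BrCBr
Why: Lombardo methylenation converts the hindered ketone into the exocyclic methylene without base, so C10 should not epimerize and the C9 acetate should not be eliminated; esters and the amide are inert.

**Step 16**
Reactants: 25 the amide acetonide
Product: 26 target
Conditions: AcOH/H2O (4:1), 50 °C
Reagents that add atoms: none
Why: Acidic hydrolysis of the dioxolane frees O7 and O8, and the γ-hydroxyl O7 lactonizes onto the neighbouring dimethylamide (intramolecular acyl transfer, five-membered ring); O9 is acetylated and O8 is tertiary and β, so only O7 can close, and C7, C8 and C17 keep their configurations.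

**Compound list**
1 | 1,2:5,6-di-O-isopropylidene-α-D-glucofuranose (diacetone-D-glucose) | CC1(C)O[C@H]2O[C@H]([C@H]3COC(C)(C)O3)[C@H](O)[C@H]2O1 | starting material
2 | 1,2:5,6-di-O-isopropylidene-α-D-ribo-hexofuranos-3-ulose | CC1(C)O[C@H]2O[C@H]([C@H]3COC(C)(C)O3)C(=O)[C@H]2O1 | intermediate
3 | N,N-dimethylpropanamide | CCC(=O)N(C)C | starting material
4 | lithium (Z)-enolate of 3 (methyl cis to O–Li) | C/C=C(\O[Li])N(C)C | intermediate
5 | (2R)-2-(1,2:5,6-di-O-isopropylidene-α-D-allofuranos-3-C-yl)-N,N-dimethylpropanamide (tertiary 3-OH on the α-face; sugar C3 = C8, side-chain CH = C17) | CC1(C)O[C@H]2O[C@H]([C@H]3COC(C)(C)O3)[C@](O)([C@@H](C)C(=O)N(C)C)[C@H]2O1 | intermediate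
6 | 3-C-[(1R)-1-(dimethylcarbamoyl)ethyl]-2,3:5,6-di-O-isopropylidene-D-allofuranose (lactol, anomer mixture; sugar C1–C5 = C6–C10) | OC1O[C@H]([C@H]2COC(C)(C)O2)[C@]3(OC(C)(C)O[C@@H]13)[C@@H](C)C(=O)N(C)C | intermediate
7 | potassium C9-alkoxide of the ring-opened alkene (vinyl on C7; C7/C8 dioxolane; terminal C10 dioxolane) | C=C[C@@H]1OC(C)(C)O[C@]1([C@@H](C)C(=O)N(C)C)[C@H](O[K])[C@H]2COC(C)(C)O2 | intermediate
8 | C9 acetate: 2,2-dimethyl-1,3-dioxolane across O7/O8 carrying vinyl (C7), the (17R)-1-(dimethylcarbamoyl)ethyl group and the C9 acetoxymethine (C8), which bears the terminal isopropylidene diol; C7, C8, C9, C17 as in 26 | C=C[C@@H]1OC(C)(C)O[C@]1([C@@H](C)C(=O)N(C)C)[C@H](OC(C)=O)[C@H]2COC(C)(C)O2 | intermediate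
9 | α-acetoxy aldehyde (C10 = CHO; otherwise as 8) | C=C[C@@H]1OC(C)(C)O[C@]1([C@@H](C)C(=O)N(C)C)[C@H](OC(C)=O)C=O | intermediate
10 | 2-nitroethanol | OCC[N+](=O)[O-] | starting material
11 | nitro diol (C10 carbinol, C11 nitro, C12 CH2OH; epimer mixture at C10 and C11) | C=C[C@@H]1OC(C)(C)O[C@]1([C@@H](C)C(=O)N(C)C)[C@H](OC(C)=O)C(O)C(CO)[N+](=O)[O-] | intermediate
12 | (E)-2-nitroallyl acetate: AcOCH2(C12)–C11(NO2)=C10H–C9H(OAc)– attached to the C7/C8 dioxolane of 8 (minor Z isomer tolerated) | C=C[C@@H]1OC(C)(C)O[C@]1([C@@H](C)C(=O)N(C)C)[C@H](OC(C)=O)/C=C(\COC(C)=O)[N+](=O)[O-] | intermediate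
13 | 3-methylpentane-2,4-dione | CC(=O)C(C)C(C)=O | starting material
14 | 3-bromo-2-methylprop-1-ene | C=C(C)CBr | starting material
15 | dilithium dienolate (dianion) of 13 | [Li]OC(=C)C(C)=C(C)O[Li] | intermediate
16 | 3,7-dimethyloct-7-ene-2,4-dione (C13 = acetyl methyl, C14, C1, C2, C3, C4, C5 with C16, terminal CH2) | CC(=O)C(C)C(=O)CCC(C)=C | intermediate
17 | nitroallyl diketone: C1 of the diketone bonded to C10, terminal nitroalkene C11(NO2)=C12H2 (C1 epimers) | C=C([N+](=O)[O-])[C@@H](C(C)(C(C)=O)C(=O)CCC(C)=C)[C@@H](OC(C)=O)[C@@]1([C@@H](C)C(=O)N(C)C)OC(C)(C)O[C@H]1C=C | intermediate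
18 | nitrocyclohexanone: ring A with C14 ketone, C1 (methyl and 5-methylhex-5-enoyl), C10 (C9 side chain), C11 nitro (epimers); C2 acyl trans to C9 | O=[N+]([O-])C1CCC(=O)[C@](C)(C(=O)CCC(C)=C)[C@H]1[C@@H](OC(C)=O)[C@@]2([C@@H](C)C(=O)N(C)C)OC(C)(C)O[C@H]2C=C | intermediate
19 | C14 alcohol (OH axial, trans to the C1 methyl) | O=[N+]([O-])C1CC[C@H](O)[C@](C)(C(=O)CCC(C)=C)[C@H]1[C@@H](OC(C)=O)[C@@]2([C@@H](C)C(=O)N(C)C)OC(C)(C)O[C@H]2C=C | intermediate
20 | C14 acetate, C2 ketone | O=[N+]([O-])C1CC[C@H](OC(C)=O)[C@](C)(C(=O)CCC(C)=C)[C@H]1[C@@H](OC(C)=O)[C@@]2([C@@H](C)C(=O)N(C)C)OC(C)(C)O[C@H]2C=C | intermediate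
21 | (2R)-alcohol | O=[N+]([O-])C1CC[C@H](OC(C)=O)[C@](C)([C@H](O)CCC(C)=C)[C@H]1[C@@H](OC(C)=O)[C@@]2([C@@H](C)C(=O)N(C)C)OC(C)(C)O[C@H]2C=C | intermediate
22 | C2 propionate (metathesis precursor: vinyl on C7, isopropenyl end at C5) | O=[N+]([O-])C1CC[C@H](OC(C)=O)[C@](C)([C@H](OC(=O)CC)CCC(C)=C)[C@H]1[C@@H](OC(C)=O)[C@@]2([C@@H](C)C(=O)N(C)C)OC(C)(C)O[C@H]2C=C | intermediate
23 | bicyclic nitro compound: ring A fused to the ten-membered ring (5Z), C7/C8 acetonide, C17 dimethylamide, C11 nitro | O=[N+]([O-])C1CC[C@H](OC(C)=O)[C@@]2(C)[C@H]1[C@@H](OC(C)=O)[C@@]3([C@@H](C)C(=O)N(C)C)OC(C)(C)O[C@H]3/C=C(/C)CC[C@H]2OC(=O)CC | intermediate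
24 | C11 ketone | O=C1CC[C@H](OC(C)=O)[C@@]2(C)[C@H]1[C@@H](OC(C)=O)[C@@]3([C@@H](C)C(=O)N(C)C)OC(C)(C)O[C@H]3/C=C(/C)CC[C@H]2OC(=O)CC | intermediate
25 | 11(20)-methylene compound (C7/C8 acetonide, C17 dimethylamide) | C=C1CC[C@H](OC(C)=O)[C@@]2(C)[C@H]1[C@@H](OC(C)=O)[C@@]3([C@@H](C)C(=O)N(C)C)OC(C)(C)O[C@H]3/C=C(/C)CC[C@H]2OC(=O)CC | intermediate
26 | target, (1R,2R,5Z,7S,8S,9R,10S,14S,17R) in briarane numbering | C=C1CC[C@H](OC(C)=O)[C@@]2(C)[C@H]1[C@@H](OC(C)=O)[C@@]1(O)[C@H](/C=C(/C)CC[C@H]2OC(=O)CC)OC(=O)[C@@H]1C | target

**Step count**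
Total: 16 steps. Longest linear sequence: 15 steps (1–6, then 8–16).

**Steps most likely to fail**

Step 8 (key step). The ring closure of 17 may run through the more substituted enolate terminus C3, giving the regioisomeric cyclohexanone. The facial pairing at C1 may be poor, or a second diketonate may capture 17 before it cyclizes. The fallback sets out from 12 and comes back at 18. The annulation is run with the symmetrical diketone 13 in place of 16 (Cs2CO3, MeCN), so that both α′-carbons are equivalent methyl groups and C1 becomes stereogenic only in the ring closure. This should give the acetyl nitrocyclohexanone F1. Its acetyl methyl group is then extended by kinetic enolate alkylation (LiN(SiMe3)2, 2 equiv, THF, −78 °C, nitronate formed first; then 14) to return to 18.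

Step 13. Oligomerization by cross-metathesis may outrun closure of the ten-membered ring, or the catalyst may stall at the hindered 1,1-disubstituted alkene. The fallback sets out from 22 and comes back at 26. The order is changed so that the ring is closed on a γ-lactone template instead of the dioxolane. Compound 22 is first treated as in step 16 (AcOH/H2O) to give the hydroxy lactone diene F2, in which C6 and C9 already have the trans relation across C7–C8 that the target ring needs. Ring-closing metathesis should then give the macrocyclic nitro lactone F3, the buffered TiCl3 Nef reaction the keto lactone F4, and Lombardo methylenation the target 26.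

Step 6. The E1cB step may lose the wrong acetate, giving the 1-substituted 2-nitroallyl isomer that would reverse the regiochemistry of step 8, and C9 may epimerize under the basic nitroaldol conditions. The fallback sets out from 9 and comes back at 12. The C12 carbon is introduced only after the nitroalkene is in place. Henry addition of nitromethane to 9 (i-Pr2NEt cat.) gives the nitro alcohol F5. Acetylation and elimination (Ac2O, DMAP) give the (E)-nitroalkene F6. A Morita–Baylis–Hillman-type hydroxymethylation at C11 (aqueous formaldehyde, imidazole, THF) gives the hydroxymethyl nitroalkene F7, which can only carry its CH2OH on C11. Acetylation (Ac2O, pyridine) then returns to 12.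

**Further compounds**
F1 | step 8 | acetyl nitrocyclohexanone (analogue of 18 with acetyl in place of the 5-methylhex-5-enoyl group on C1) | O=[N+]([O-])C1CCC(=O)[C@](C)(C(C)=O)[C@H]1[C@@H](OC(C)=O)[C@@]2([C@@H](C)C(=O)N(C)C)OC(C)(C)O[C@H]2C=C
F2 | step 13 | hydroxy lactone diene (γ-lactone and free C8–OH in place, C11 nitro, ten-membered ring still open) | O=[N+]([O-])C1CC[C@H](OC(C)=O)[C@](C)([C@H](OC(=O)CC)CCC(C)=C)[C@H]1[C@@H](OC(C)=O)[C@@]2(O)[C@H](C=C)OC(=O)[C@@H]2C
F3 | step 13 | macrocyclic nitro lactone (11-nitro analogue of 26 lacking C20) | O=[N+]([O-])C1CC[C@H](OC(C)=O)[C@@]2(C)[C@H]1[C@@H](OC(C)=O)[C@@]1(O)[C@H](/C=C(/C)CC[C@H]2OC(=O)CC)OC(=O)[C@@H]1C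
F4 | step 13 | keto lactone (11-oxo analogue of 26 lacking C20) | O=C1CC[C@H](OC(C)=O)[C@@]2(C)[C@H]1[C@@H](OC(C)=O)[C@@]1(O)[C@H](/C=C(/C)CC[C@H]2OC(=O)CC)OC(=O)[C@@H]1C
F5 | step 6 | nitro alcohol (C10 carbinol, C11 CH2NO2; C10 epimers) | C=C[C@@H]1OC(C)(C)O[C@]1([C@@H](C)C(=O)N(C)C)[C@H](OC(C)=O)C(O)C[N+](=O)[O-]
F6 | step 6 | (E)-nitroalkene (C10=C11, no C12) | C=C[C@@H]1OC(C)(C)O[C@]1([C@@H](C)C(=O)N(C)C)[C@H](OC(C)=O)/C=C/[N+](=O)[O-]
F7 | step 6 | hydroxymethyl nitroalkene (C12 CH2OH on C11; the alcohol of 12) | C=C[C@@H]1OC(C)(C)O[C@]1([C@@H](C)C(=O)N(C)C)[C@H](OC(C)=O)/C=C(\CO)[N+](=O)[O-]
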